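## Retrosynthetic overview

1. Ring C (pyranone) is closed last, through the O1–C2 ether bond, by an intramolecular Mitsunobu reaction of a 2'-hydroxyaryl ketone that carries the neopentyl CH2OH group.
2. The cyclobutene (bond between the cyclobutene CH2 and ring B) comes from a palladium-catalysed C(sp3)–H arylation of a methyl group on the aryl-bearing quaternary carbon.
3. The quaternary centre comes from a chelate-controlled methylation of a β-hydroxy ester dianion (Fráter–Seebach). The carbinol carbon is a relay stereocentre and is later oxidised to the C4 ketone.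
4. The key C3–C4 bond joins the two halves in an intermolecular Evans syn-aldol addition of a ring-B arylacetyl oxazolidinone to a ring-A benzaldehyde.
5. Ring order: rings A and B are bought as benzene derivatives, the four-membered ring is formed first, the pyranone ring last.

Target as read from the SMILES: spiro carbon C3 is S (priorities C4 > C2 > aryl carbon > cyclobutene CH2). rt = room temperature.

## Route

Step 1
Reactants: 1 (2,3-dimethoxyphenyl)acetic acid
Product: 2 (6-bromo-2,3-dimethoxyphenyl)acetic acid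
Conditions: NBS, MeCN, rt
Reagents that add atoms: N-bromosuccinimide O=C1CCC(=O)N1Br
Why: Electrophilic aromatic bromination; the unhindered 3-methoxy group directs para to C6 (also ortho to the CH2CO2H group) while the twisted 2-methoxy group is a weak director, as is known for 2,3-dimethoxybenzaldehyde.

Step 2
Reactants: 2 (6-bromo-2,3-dimethoxyphenyl)acetic acid; 3 (4R)-4-benzyl-1,3-oxazolidin-2-one
Product: 5 (4R)-4-benzyl-3-[(6-bromo-2,3-dimethoxyphenyl)acetyl]-1,3-oxazolidin-2-one, via mixed pivalic anhydride 4 (not isolated)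
Conditions: PivCl, Et3N, THF, −20 °C; then 3, LiCl, −20 °C → rt
Reagents that add atoms: pivaloyl chloride CC(C)(C)C(Cl)=O (acyl group kept in 4 only)
Why: N-acylation of the Evans auxiliary through the mixed anhydride is a standard way to load arylacetic acids and touches no stereocentre.

Step 3
Reactants: 6 2-hydroxy-4,6-dimethoxybenzaldehyde
Product: 7 4,6-dimethoxy-2-(methoxymethoxy)benzaldehyde
Conditions: MOMCl, iPr2NEt, CH2Cl2, 0 °C → rt
Reagents that add atoms: chloromethyl methyl ether COCCl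
Why: O-alkylation of the phenol (Williamson-type) masks the acidic OH for the enolate steps; the MOM acetal is removed later by acid.

Step 4
Reactants: 5 (4R)-4-benzyl-3-[(6-bromo-2,3-dimethoxyphenyl)acetyl]-1,3-oxazolidin-2-one; 7 4,6-dimethoxy-2-(methoxymethoxy)benzaldehyde
Product: 10 (4R)-4-benzyl-3-[(2R,3R)-2-(6-bromo-2,3-dimethoxyphenyl)-3-[4,6-dimethoxy-2-(methoxymethoxy)phenyl]-3-hydroxypropanoyl]-1,3-oxazolidin-2-one, via Z-boron enolate 8 (not isolated), via boron aldolate 9 (not isolated)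
Conditions: Bu2BOTf, iPr2NEt, CH2Cl2, 0 °C; 7, −78 → 0 °C; then pH 7 buffer, MeOH, H2O2, 0 °C
Reagents that add atoms: dibutylboron triflate CCCCB(CCCC)OS(=O)(=O)C(F)(F)F (boron kept in 8 and 9 only)
Why: Evans syn-aldol addition; the Z-boron enolate reacts through a closed Zimmerman–Traxler chair on the face away from the benzyl group of the (R)-auxiliary, which sets the carbinol carbon as 3R (and C2 as 2R, a centre that is erased in step 7).

Step 5
Reactants: 10 aldol adduct
Product: 12 (2R,3R)-2-(6-bromo-2,3-dimethoxyphenyl)-3-[4,6-dimethoxy-2-(methoxymethoxy)phenyl]-3-hydroxypropanoic acid, via lithium percarboxylate 11 (not isolated)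
Conditions: LiOH, H2O2, THF/H2O, 0 °C; Na2SO3; then 1 M HCl to pH 3, 0 °C
Reagents that add atoms: hydrogen peroxide OO; lithium hydroxide [Li+].[OH-] (lithium kept in 11 only)
Why: Hydroperoxide-mediated imide hydrolysis attacks the exocyclic carbonyl selectively even in hindered adducts, sulfite reduces the percarboxylate, and neither stereocentre is touched.

Step 6
Reactants: 12 hydroxy acid
Product: 13 methyl (2R,3R)-2-(6-bromo-2,3-dimethoxyphenyl)-3-[4,6-dimethoxy-2-(methoxymethoxy)phenyl]-3-hydroxypropanoate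
Conditions: MeI, KHCO3, DMF, rt
Reagents that add atoms: iodomethane IC
Why: SN2 O-methylation of the carboxylate under near-neutral conditions avoids retro-aldol cleavage and acid ionisation of the electron-rich benzylic alcohol.

Step 7
Reactants: 13 β-hydroxy ester
Product: 15 methyl (2R,3S)-2-(6-bromo-2,3-dimethoxyphenyl)-3-[4,6-dimethoxy-2-(methoxymethoxy)phenyl]-3-hydroxy-2-methylpropanoate, via dilithium dianion 14 (not isolated)
Conditions: LiN(iPr)2 (2.5 equiv), THF, −78 → −40 °C; MeI, DMPU, −78 → −40 °C; AcOH, −78 °C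
Reagents that add atoms: iodomethane IC; lithium diisopropylamide [Li+].CC(C)[N-]C(C)C (lithium kept in 14 only)
Why: Fráter–Seebach alkylation; in the lithium-chelated alkoxide–enolate MeI adds to the enolate face anti to the aryl group on the carbinol carbon, so the carbinol centre dictates the new quaternary centre as 2R whatever the former C2 configuration was (the C3 descriptor changes from R to S only through the priority change).

Step 8
Reactants: 15 quaternary β-hydroxy ester
Product: 16 (1R,2S)-2-(6-bromo-2,3-dimethoxyphenyl)-1-[4,6-dimethoxy-2-(methoxymethoxy)phenyl]-2-methylpropane-1,3-diol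
Conditions: LiAlH4, THF, 0 °C; then H2O, aq NaOH
Reagents that add atoms: none
Why: Hydride reduction of the ester to the primary alcohol; the aryl bromide, the MOM acetal and both stereocentres are inert to LiAlH4 at 0 °C.

Step 9
Reactants: 16 diol
Product: 17 (1R,2S)-2-(6-bromo-2,3-dimethoxyphenyl)-3-[(tert-butyldimethylsilyl)oxy]-1-[4,6-dimethoxy-2-(methoxymethoxy)phenyl]-2-methylpropan-1-ol
Conditions: TBSCl, imidazole, DMF, 0 °C
Reagents that add atoms: tert-butyldimethylsilyl chloride CC(C)(C)[Si](C)(C)Cl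
Why: Silylation is selective for the primary hydroxyl over the hindered secondary benzylic one.

Step 10
Reactants: 17 mono-silyl ether
Product: 18 (2S)-2-(6-bromo-2,3-dimethoxyphenyl)-3-[(tert-butyldimethylsilyl)oxy]-1-[4,6-dimethoxy-2-(methoxymethoxy)phenyl]-2-methylpropan-1-one
Conditions: Dess–Martin periodinane, pyridine, CH2Cl2, 0 °C → rt
Reagents that add atoms: none
Why: Dess–Martin oxidation turns the relay carbinol into the C4 ketone under buffered conditions; the neighbouring quaternary centre has no α-hydrogen and cannot epimerise.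

Step 11
Reactants: 18 bromo ketone
Product: 19 [(7S)-7-{[(tert-butyldimethylsilyl)oxy]methyl}-4,5-dimethoxybicyclo[4.2.0]octa-1,3,5-trien-7-yl][4,6-dimethoxy-2-(methoxymethoxy)phenyl]methanone
Conditions: Pd(OAc)2 (10 mol %), [HP(tBu)3]BF4 (20 mol %), K2CO3, DMF, 140 °C
Reagents that add atoms: none
Why: Palladium-catalysed C(sp3)–H arylation (Baudoin-type benzocyclobutene synthesis); zerovalent palladium inserts into the C–Br bond, carbonate-assisted concerted metalation–deprotonation of the methyl group gives a five-membered divalent palladacycle, and reductive elimination closes the four-membered ring without touching the quaternary stereocentre.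

Step 12
Reactants: 19 protected benzocyclobutene ketone
Product: 20 [(7S)-7-(hydroxymethyl)-4,5-dimethoxybicyclo[4.2.0]octa-1,3,5-trien-7-yl](2-hydroxy-4,6-dimethoxyphenyl)methanone
Conditions: HCl (1.25 M in MeOH), 40 °C
Reagents that add atoms: none
Why: Acid-catalysed methanolysis cleaves the MOM acetal and the primary TBS ether in one operation; with C4 now a ketone no acid-labile benzylic alcohol is left.

Step 13
Reactants: 20 hydroxy ketone phenol
Product: 21 (3S)-4',5,5',7-tetramethoxyspiro[chromane-3,7'-bicyclo[4.2.0]octa[1,3,5]trien]-4-one (CNP0192565.1)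
Conditions: PPh3, DIAD, THF, 0 °C → rt
Reagents that add atoms: none
Why: Intramolecular Mitsunobu etherification; the acidic ortho-acyl phenol displaces the activated primary alcohol in a 6-exo closure under neutral conditions that cannot trigger retro-aldol loss of formaldehyde, and the stereocentre is not involved.

## Compound list

1 | (2,3-dimethoxyphenyl)acetic acid | OC(=O)Cc1cccc(OC)c1OC | starting material
2 | (6-bromo-2,3-dimethoxyphenyl)acetic acid | OC(=O)Cc1c(Br)ccc(OC)c1OC | intermediate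
3 | (4R)-4-benzyl-1,3-oxazolidin-2-one | O=C1N[C@H](Cc2ccccc2)CO1 | starting material
4 | (6-bromo-2,3-dimethoxyphenyl)acetic pivalic anhydride | CC(C)(C)C(=O)OC(=O)Cc1c(Br)ccc(OC)c1OC | intermediate (not isolated)
5 | (4R)-4-benzyl-3-[(6-bromo-2,3-dimethoxyphenyl)acetyl]-1,3-oxazolidin-2-one | O=C(Cc1c(Br)ccc(OC)c1OC)N1C(=O)OC[C@H]1Cc1ccccc1 | intermediate
6 | 2-hydroxy-4,6-dimethoxybenzaldehyde | O=Cc1c(O)cc(OC)cc1OC | starting material
7 | 4,6-dimethoxy-2-(methoxymethoxy)benzaldehyde | O=Cc1c(OCOC)cc(OC)cc1OC | intermediate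
8 | Z-dibutylboron enolate of 5 | CCCCB(CCCC)O/C(=C\c1c(Br)ccc(OC)c1OC)N1C(=O)OC[C@H]1Cc1ccccc1 | intermediate (not isolated)
9 | dibutylboron aldolate of 10 | O=C([C@H](c1c(Br)ccc(OC)c1OC)[C@@H](OB(CCCC)CCCC)c1c(OCOC)cc(OC)cc1OC)N1C(=O)OC[C@H]1Cc1ccccc1 | intermediate (not isolated)
10 | (4R)-4-benzyl-3-[(2R,3R)-2-(6-bromo-2,3-dimethoxyphenyl)-3-[4,6-dimethoxy-2-(methoxymethoxy)phenyl]-3-hydroxypropanoyl]-1,3-oxazolidin-2-one | O=C([C@H](c1c(Br)ccc(OC)c1OC)[C@@H](O)c1c(OCOC)cc(OC)cc1OC)N1C(=O)OC[C@H]1Cc1ccccc1 | intermediate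
11 | lithium (2R,3R)-2-(6-bromo-2,3-dimethoxyphenyl)-3-[4,6-dimethoxy-2-(methoxymethoxy)phenyl]-3-hydroxypropaneperoxoate | [Li+].[O-]OC(=O)[C@H](c1c(Br)ccc(OC)c1OC)[C@@H](O)c1c(OCOC)cc(OC)cc1OC | intermediate (not isolated)
12 | (2R,3R)-2-(6-bromo-2,3-dimethoxyphenyl)-3-[4,6-dimethoxy-2-(methoxymethoxy)phenyl]-3-hydroxypropanoic acid | OC(=O)[C@H](c1c(Br)ccc(OC)c1OC)[C@@H](O)c1c(OCOC)cc(OC)cc1OC | intermediate
13 | methyl (2R,3R)-2-(6-bromo-2,3-dimethoxyphenyl)-3-[4,6-dimethoxy-2-(methoxymethoxy)phenyl]-3-hydroxypropanoate | COC(=O)[C@H](c1c(Br)ccc(OC)c1OC)[C@@H](O)c1c(OCOC)cc(OC)cc1OC | intermediate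
14 | chelated dilithium alkoxide–enolate dianion of 13 (enolate oxygen cis to the carbinol carbon) | [Li+].[Li+].[O-]/C(OC)=C(/c1c(Br)ccc(OC)c1OC)[C@@H]([O-])c1c(OCOC)cc(OC)cc1OC | intermediate (not isolated)
15 | methyl (2R,3S)-2-(6-bromo-2,3-dimethoxyphenyl)-3-[4,6-dimethoxy-2-(methoxymethoxy)phenyl]-3-hydroxy-2-methylpropanoate | COC(=O)[C@](C)(c1c(Br)ccc(OC)c1OC)[C@@H](O)c1c(OCOC)cc(OC)cc1OC | intermediate
16 | (1R,2S)-2-(6-bromo-2,3-dimethoxyphenyl)-1-[4,6-dimethoxy-2-(methoxymethoxy)phenyl]-2-methylpropane-1,3-diol | OC[C@](C)(c1c(Br)ccc(OC)c1OC)[C@@H](O)c1c(OCOC)cc(OC)cc1OC | intermediate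
17 | (1R,2S)-2-(6-bromo-2,3-dimethoxyphenyl)-3-[(tert-butyldimethylsilyl)oxy]-1-[4,6-dimethoxy-2-(methoxymethoxy)phenyl]-2-methylpropan-1-ol | CC(C)(C)[Si](C)(C)OC[C@](C)(c1c(Br)ccc(OC)c1OC)[C@@H](O)c1c(OCOC)cc(OC)cc1OC | intermediate
18 | (2S)-2-(6-bromo-2,3-dimethoxyphenyl)-3-[(tert-butyldimethylsilyl)oxy]-1-[4,6-dimethoxy-2-(methoxymethoxy)phenyl]-2-methylpropan-1-one | CC(C)(C)[Si](C)(C)OC[C@](C)(c1c(Br)ccc(OC)c1OC)C(=O)c1c(OCOC)cc(OC)cc1OC | intermediate
19 | [(7S)-7-{[(tert-butyldimethylsilyl)oxy]methyl}-4,5-dimethoxybicyclo[4.2.0]octa-1,3,5-trien-7-yl][4,6-dimethoxy-2-(methoxymethoxy)phenyl]methanone | CC(C)(C)[Si](C)(C)OC[C@@]1(Cc2ccc(OC)c(OC)c21)C(=O)c1c(OCOC)cc(OC)cc1OC | intermediate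
20 | [(7S)-7-(hydroxymethyl)-4,5-dimethoxybicyclo[4.2.0]octa-1,3,5-trien-7-yl](2-hydroxy-4,6-dimethoxyphenyl)methanone | OC[C@@]1(Cc2ccc(OC)c(OC)c21)C(=O)c1c(O)cc(OC)cc1OC | intermediate
21 | (3S)-4',5,5',7-tetramethoxyspiro[chromane-3,7'-bicyclo[4.2.0]octa[1,3,5]trien]-4-one | COc1cc(OC)c2c(c1)OC[C@@]1(Cc3ccc(OC)c(OC)c31)C2=O | target

## Step count and risks

Total step count: 13. Longest linear sequence: 12 steps (steps 1, 2 and 4–13); step 3 is the one-step side branch.

The three steps most likely to fail: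

Step 4 (aldol). Both partners are hindered: the enolate carries a 2,6-disubstituted aryl group, and the aldehyde is 2,6-disubstituted, electron-rich and weakly electrophilic. The fallback sets out from 2 and 7 and comes back at 15. Esterify 2 (MeI, KHCO3, DMF) to methyl (6-bromo-2,3-dimethoxyphenyl)acetate F1. Add its lithium enolate (LiN(iPr)2, THF, −78 °C), which is far smaller than the auxiliary-bearing boron enolate, to 7 to get the racemic stereoisomer mixture of methyl 2-(6-bromo-2,3-dimethoxyphenyl)-3-[4,6-dimethoxy-2-(methoxymethoxy)phenyl]-3-hydroxypropanoate F2. Methylate its dianion as in step 7; by the same relay this gives one racemic diastereomer, made of 15 and its mirror image methyl (2S,3R)-2-(6-bromo-2,3-dimethoxyphenyl)-3-[4,6-dimethoxy-2-(methoxymethoxy)phenyl]-3-hydroxy-2-methylpropanoate F3. Separate the two by preparative chromatography on a chiral stationary phase; 15 rejoins the route at step 8.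

Step 11 (C–H arylation). The hindered aryl ketone may suffer protodebromination or decomposition at 140 °C before the methyl C–H bond is cleaved. The fallback sets out from 16 and comes back at 19. Tie the diol up (tBu2Si(OTf)2, 2,6-lutidine, CH2Cl2, 0 °C) as the di-tert-butylsilylene acetal of 16 F4. Run the same palladium-catalysed arylation on this ketone-free substrate to get the benzocyclobutene silylene acetal F5. Remove the silylene with HF·pyridine to give the benzocyclobutene diol F6. Silylate the primary hydroxyl (TBSCl, imidazole) to give the benzocyclobutene mono-TBS ether F7. Oxidise with Dess–Martin periodinane to reach 19.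

Step 13 (Mitsunobu). The substitution is at a neopentyl carbon, and the nucleophile is a hydrogen-bonded, weakly nucleophilic phenol. The fallback sets out from 19 and comes back at 21, and forms the O1–C2 bond by carbonyl addition instead of substitution. Remove only the TBS group (HF·pyridine, THF, 0 °C) to give the MOM-protected hydroxy ketone F8. Oxidise with Dess–Martin periodinane to the keto aldehyde F9. Treat with HCl in MeOH, which frees the phenol and closes it onto the aldehyde as the cyclic mixed acetal, the 2-methoxychromanone F10 (both C2 epimers). Reduce the acetal carbon with Et3SiH and BF3·OEt2 in CH2Cl2 at −78 °C (ionic hydrogenation through the oxocarbenium ion; the low temperature spares the C4 ketone) to give 21.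

## Further compounds

F1 | step 4 | methyl (6-bromo-2,3-dimethoxyphenyl)acetate | COC(=O)Cc1c(Br)ccc(OC)c1OC
F2 | step 4 | methyl 2-(6-bromo-2,3-dimethoxyphenyl)-3-[4,6-dimethoxy-2-(methoxymethoxy)phenyl]-3-hydroxypropanoate, racemic mixture of all four stereoisomers | COC(=O)C(c1c(Br)ccc(OC)c1OC)C(O)c1c(OCOC)cc(OC)cc1OC
F3 | step 4 | methyl (2S,3R)-2-(6-bromo-2,3-dimethoxyphenyl)-3-[4,6-dimethoxy-2-(methoxymethoxy)phenyl]-3-hydroxy-2-methylpropanoate (mirror image of 15) | COC(=O)[C@@](C)(c1c(Br)ccc(OC)c1OC)[C@H](O)c1c(OCOC)cc(OC)cc1OC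
F4 | step 11 | di-tert-butylsilylene acetal of 16 (2,2-di-tert-butyl-1,3,2-dioxasilinane, both stereocentres as in 16) | CC(C)(C)[Si]1(C(C)(C)C)OC[C@](C)(c2c(Br)ccc(OC)c2OC)[C@H](c2c(OCOC)cc(OC)cc2OC)O1
F5 | step 11 | benzocyclobutene silylene acetal (spiro carbon as in 19, carbinol carbon as in 16) | CC(C)(C)[Si]1(C(C)(C)C)OC[C@@]2(Cc3ccc(OC)c(OC)c32)[C@H](c2c(OCOC)cc(OC)cc2OC)O1
F6 | step 11 | [4,6-dimethoxy-2-(methoxymethoxy)phenyl][7-(hydroxymethyl)-4,5-dimethoxybicyclo[4.2.0]octa-1,3,5-trien-7-yl]methanol (stereocentres as in F5) | OC[C@@]1(Cc2ccc(OC)c(OC)c21)[C@@H](O)c1c(OCOC)cc(OC)cc1OC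
F7 | step 11 | primary mono-TBS ether of F6 | CC(C)(C)[Si](C)(C)OC[C@@]1(Cc2ccc(OC)c(OC)c21)[C@@H](O)c1c(OCOC)cc(OC)cc1OC
F8 | step 13 | [7-(hydroxymethyl)-4,5-dimethoxybicyclo[4.2.0]octa-1,3,5-trien-7-yl][4,6-dimethoxy-2-(methoxymethoxy)phenyl]methanone (spiro carbon as in 19) | OC[C@@]1(Cc2ccc(OC)c(OC)c21)C(=O)c1c(OCOC)cc(OC)cc1OC
F9 | step 13 | 7-[4,6-dimethoxy-2-(methoxymethoxy)benzoyl]-4,5-dimethoxybicyclo[4.2.0]octa-1,3,5-triene-7-carbaldehyde (spiro carbon as in 19) | O=C[C@@]1(Cc2ccc(OC)c(OC)c21)C(=O)c1c(OCOC)cc(OC)cc1OC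
F10 | step 13 | 2,4',5,5',7-pentamethoxyspiro[chromane-3,7'-bicyclo[4.2.0]octa[1,3,5]trien]-4-one (spiro carbon as in 21, both C2 epimers) | COc1cc(OC)c2c(c1)OC(OC)[C@@]1(Cc3ccc(OC)c(OC)c31)C2=O
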